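(The readings stem from a simulated flask with constants of no real substance; scatter was added.)

Percentage points are your unit here: call s the share of target in target plus uncatalysed product, the selectivity of the flask.

| setting | north-west | east | north-east | midnight | autumn | dusk |
|---|---|---|---|---|---|---|
| starting material | 0.50 M | 0.50 M | 0.50 M | 0.50 M | 0.50 M | 0.50 M |
| second substrate | 0.25 M | 0.25 M | 0.25 M | 0.250 M | 0.250 M | 0.250 M (fed, over 40 h) |
| reagent | 0.35 M | 0.17 M | 0.70 M | 0.350 M | 0.350 M (fed, over 40 h) | 0.350 M |
| free catalyst | 0.30 mM | 0.30 mM | 0.30 mM | 0.30 mM | 0.30 mM | 0.30 mM |
| remark | run made earlier | run made earlier | run made earlier | everything together at the start | all else is in the flask from the start; the feed brings no volume worth counting | all else is in the flask from the start; the feed brings no volume worth counting |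
| time |  |  |  | 4.0 d | 4.0 d | 4.0 d |

- north-west (time / d: target / %, uncatalysed product / %): 0.417: 4.6, 8.3; 0.833: 8.8, 13.0; 1.25: 11.7, 15.7; 1.67: 9.9, 17.4; 2.08: 13.9, 21.0; 2.50: 13.8, 22.4
- east (time / d: target / %, uncatalysed product / %): 0.250: 0.9, 2.1; 0.833: 4.3, 2.9; 1.25: 3.9, 9.5; 2.00: 6.1, 9.7; 3.00: 6.6, 10.7; 4.00: 6.4, 12.3
- north-east (time / d: target / %, uncatalysed product / %): 0.333: 7.8, 11.4; 0.500: 10.0, 16.2; 0.833: 13.6, 23.1; 1.67: 24.0, 33.1; 2.50: 27.4, 37.9; 4.00: 31.1, 43.1

(each reading ± 1 percentage point)

- the earlier runs were read with a standard deviation of 1 percentage point
- reactions considered so far: catalyst intermediate B -> spent catalyst; second substrate + free catalyst <-> catalyst intermediate B; reagent + catalyst intermediate A -> free catalyst + target; starting material + free catalyst <-> catalyst intermediate A; reagent + catalyst intermediate B -> free catalyst + second product; starting material + reagent -> uncatalysed product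

1. which flask leads in share of target in target plus uncatalysed product ("all alike" within 1.5 percentage points) (midnight / autumn / dusk / all alike)
2. share of target in target plus uncatalysed product at the end, midnight
3. share of target in target plus uncatalysed product at the end, autumn
4. share of target in target plus uncatalysed product at the end, dusk

Freeze the reagent first. Target and uncatalysed product each form in a step taking one reagent, so reagent cancels from their split, and s follows the catalyst standing as catalyst intermediate A. Catalyst is lost from catalyst intermediate B, which second substrate makes and reagent clears, so rank your flasks by ρ, reagent over second substrate.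

The last readings form a ladder. The east run gives 34.2% at ρ of 0.680, the north-west run 38.1% at 1.40, and the north-east run 41.9% at 2.80, higher at each step . Take the east reading as the floor and the north-east reading as the ceiling. The floor is soft, since it rests on a target of 6.4% read to 1 percentage point.

Now tighten. Midnight repeats the north-west recipe, so put it near 38.1%. Autumn starts without reagent, so ρ starts low and you place it between the floor and 38.1%. Dusk starts with its reagent in and without second substrate, so ρ starts high and you place it between 38.1% and the ceiling.

The forecast names dusk as leader, with 39%, 36% and 48% for midnight, autumn and dusk, holding that "Feeding second substrate frees catalyst early, spares reagent and slows death"; its dusk figure stands above this ceiling.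

The flasks give 38.1% for midnight, 34.2% for autumn and 40.8% for dusk, so dusk leads, under the ceiling, while autumn sits on the floor.

    catalyst intermediate B → spent catalyst (k = 0.0260 h⁻¹)
    second substrate + free catalyst ⇌ catalyst intermediate B (K = 4.00 M⁻¹, k = 100 M⁻¹ h⁻¹)
    reagent + catalyst intermediate A → free catalyst + target (k = 98.0 M⁻¹ h⁻¹)
    starting material + free catalyst ⇌ catalyst intermediate A (K = 1.10 M⁻¹, k = 590 M⁻¹ h⁻¹)
    reagent + catalyst intermediate B → free catalyst + second product (k = 260 M⁻¹ h⁻¹)
    starting material + reagent → uncatalysed product (k = 0.0270 M⁻¹ h⁻¹)

Take the neighbouring flask, dusk with 1.0 M of second substrate. Its ρ is 0.350, lower than the east run's, so the ladder points below the floor of 34.2%, though this flask is fed and the rungs are not. It gives 34.5%, beside that floor, with spent catalyst at 71.4% of the catalyst charged after 4.00 d.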